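**Plan**

Ring labels: A is the trioxygenated ring (C1–OH, C2–OH central, C3–O–ring B, C5–CH2). B is the para-phenylene. C carries CH2CH2, O–ring D and OH on three adjacent carbons. D is the ortho-phenylene.
Cuts, in retrosynthetic order: three O–Me phenol masks; the D-side CH2 of the A–D bridge, traced back through C=O to C(=CH2); the ring A C5–CH2 bond (retro para-Claisen, which returns that CH2 to O2 of ring A); the O2–CH2 bond of the resulting 17-membered ether; the ring D–C(vinyl) bond; the B–C ethylene bridge; the A–O–B and C–O–D aryl ether bonds.
Forward: A is joined to B and C to D by SNAr, and the halves are joined by Wittig olefination and diimide reduction. The C3 unit is then coupled to ring D, a Mitsunobu reaction closes the ether macrocycle, and heat converts it into the carbon-bridged 17-membered ring. Excision of the extra methylene and demethylation finish the synthesis.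
Enabling feature: C5 of ring A, which holds the bridge CH2, is para to C2–O. C1 and C3, the two carbons ortho to C2, both bear oxygen. An allyl group leaving O2 finds both ortho carbons blocked and can come to rest only on C5.
Stereochemistry: the target is achiral, with no stereocentre and no configured double bond. Stereocentres of transient intermediates are erased.

Key step: step 12

Remark: the Wittig stilbene is carried on as an E/Z mixture because the double bond is saturated at once. Transient sp3 centres are racemic and are drawn without configuration.

**Route**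

Step 1
Reactants: 1 o-vanillin (2-hydroxy-3-methoxybenzaldehyde)
Product: 2 3-methoxy-2-(methoxymethoxy)benzaldehyde
Conditions: MOMCl, iPr2NEt, CH2Cl2, 0 °C to rt
Reagents that add atoms: chloromethyl methyl ether (MOMCl), COCCl
Why: Williamson-type O-alkylation (MOM protection) with a reactive α-chloro ether masks the future central oxygen of ring A as an acetal that withstands the basic, olefination and reduction steps ahead and needs no hydrogenolysis for its removal.

Step 2
Reactants: 2 3-methoxy-2-(methoxymethoxy)benzaldehyde
Product: 4 3-methoxy-2-(methoxymethoxy)phenol, via aryl formate 3 (not isolated)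
Conditions: mCPBA, CH2Cl2, rt; then K2CO3 (cat.), MeOH, rt
Reagents that add atoms: 3-chloroperbenzoic acid (mCPBA), OOC(=O)c1cccc(Cl)c1
Why: In this Baeyer–Villiger (Dakin-type) oxidation the electron-rich aryl group with its ortho alkoxy donor migrates in preference to hydride, and mild methanolysis of formate 3 frees the phenol without touching the acetal.

Step 3
Reactants: 4 3-methoxy-2-(methoxymethoxy)phenol; 5 4-fluorobenzaldehyde
Product: 6 4-[3-methoxy-2-(methoxymethoxy)phenoxy]benzaldehyde
Conditions: K2CO3, DMF, 120 °C
Reagents that add atoms: none
Why: Nucleophilic aromatic substitution (SNAr) works here because the para formyl group stabilises the Meisenheimer adduct and fluoride leaves readily, which is a standard diaryl ether synthesis for bis(bibenzyl) building blocks.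

Step 4
Reactants: 7 2-bromophenol; 8 2-fluoro-3-methoxybenzaldehyde
Product: 9 2-(2-bromophenoxy)-3-methoxybenzaldehyde
Conditions: K2CO3, DMAc, 140 °C
Reagents that add atoms: none
Why: This SNAr is activated by the ortho formyl group, neither partner is enolisable (an arylacetate partner would be prone to Knoevenagel closure onto the aldehyde), and the unactivated C–Br bond stays as the later handle on ring D.

Step 5
Reactants: 9 2-(2-bromophenoxy)-3-methoxybenzaldehyde
Product: 10 [2-(2-bromophenoxy)-3-methoxyphenyl]methanol
Conditions: NaBH4, MeOH/THF, 0 °C
Reagents that add atoms: none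
Why: Borohydride reduction is chemoselective for the aldehyde and leaves the aryl bromide and the ethers untouched.

Step 6
Reactants: 10 [2-(2-bromophenoxy)-3-methoxyphenyl]methanol
Product: 11 [2-(2-bromophenoxy)-3-methoxybenzyl]triphenylphosphonium bromide
Conditions: PPh3·HBr, MeCN, reflux
Reagents that add atoms: triphenylphosphine hydrobromide, Br.c1ccc(cc1)P(c1ccccc1)c1ccccc1
Why: Acid-assisted substitution of the activated benzylic hydroxyl by PPh3 gives the phosphonium salt in one operation, and this half carries no acid-labile group.

Step 7
Reactants: 11 [2-(2-bromophenoxy)-3-methoxybenzyl]triphenylphosphonium bromide; 6 4-[3-methoxy-2-(methoxymethoxy)phenoxy]benzaldehyde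
Product: 13 A–B–C–D stilbene (E/Z mixture), via phosphonium ylide 12 (not isolated)
Conditions: K2CO3, 18-crown-6 (cat.), CH2Cl2, reflux
Reagents that add atoms: none
Why: Wittig olefination with a semi-stabilised benzylic ylide under mild solid–liquid phase-transfer conditions joins the halves and tolerates the acetal and the aryl bromide.

Step 8
Reactants: 13 A–B–C–D stilbene
Product: 14 MOM-protected bibenzyl aryl bromide
Conditions: TsNHNH2, NaOAc, THF/H2O, reflux
Reagents that add atoms: none
Why: Diimide reduction delivers two hydrogens concertedly to the C=C bond only, so the C–Br bond that catalytic hydrogenation over palladium would endanger survives, and the acetate buffer protects the acetal.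

Step 9
Reactants: 14 MOM-protected bibenzyl aryl bromide
Product: 15 2-(4-{2-[2-(2-bromophenoxy)-3-methoxyphenyl]ethyl}phenoxy)-6-methoxyphenol
Conditions: HCl (aq, cat.), MeOH, 50 °C
Reagents that add atoms: none
Why: Acid-catalysed acetal exchange (MOM cleavage) is placed here because the molecule does not yet contain the acid-sensitive styrene-type double bond.

Step 10
Reactants: 15 phenol aryl bromide; 16 2-bromoprop-2-en-1-ol
Product: 18 seco phenol–allylic alcohol, via pinacol boronate 17 (not isolated)
Conditions: B2pin2, Pd(dppf)Cl2 (cat.), KOAc, 1,4-dioxane, 90 °C; then 16, aq K3PO4, 80 °C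
Reagents that add atoms: bis(pinacolato)diboron, CC1(C)OB(OC1(C)C)B1OC(C)(C)C(C)(C)O1 (its boryl group stands in 17 and is lost again in 18)
Why: Miyaura borylation converts the aryl bromide into boronate 17, and Suzuki–Miyaura coupling in the same pot with vinylic bromide 16, a known route to 2-arylallyl alcohols, forms the ring D–C(vinyl) bond with the free phenol and alcohol tolerated.

Step 11
Reactants: 18 seco phenol–allylic alcohol
Product: 19 17-membered macrocyclic 2-arylallyl aryl ether
Conditions: PPh3, DIAD, toluene, 0 °C to rt, slow addition of 18 (final ca. 2 mM)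
Reagents that add atoms: none
Why: In this intramolecular Mitsunobu etherification the primary allylic alcohol is activated as its oxyphosphonium salt and displaced by the ring A phenoxide (SN2 and SN2' give the same constitution because the allyl unit is symmetric about its central carbon), and pseudo-high dilution favours the ring over oligomers.

Step 12
Reactants: 19 17-membered macrocyclic 2-arylallyl aryl ether
Product: 22 carbon-bridged 17-membered para-(2-arylallyl)phenol, via ortho-dienone 20 (not isolated), via para-dienone 21 (not isolated)
Conditions: PhNEt2 (degassed, ca. 0.02 M), sealed tube, 210 °C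
Reagents that add atoms: none
Why: Proposed new method: heating should start an aromatic Claisen [3,3] shift in which the terminal =CH2 of the allyl ether bonds to the OMe-bearing ortho carbon of ring A as the O–CH2 bond breaks, giving dienone 20, whose quaternary carbon has no hydrogen to lose, after which a Cope [3,3] shift passes the allyl unit on to the para carbon (21) and tautomerisation gives phenol 22, so the carbon once bound to oxygen becomes the ring A–CH2 bridge carbon. The closest known reaction is the thermal para-Claisen rearrangement of open-chain allyl ethers of 2,6-dialkoxyphenols to 4-allylphenols, and the new element is that the migrating allyl unit is a link of a macrocycle. The carbon-bridged ring is closed not end to end but by two suprafacial sigmatropic transpositions of one anchor point of the existing ring (O2 to ortho carbon to C5), with the ring size staying at 17 in 19, 20, 21 and 22. No lasting stereocentre arises, because the sp3 ring carbons of 20 and 21 are racemic and vanish on rearomatisation. The step needs para rather than ortho delivery, which the methoxy and aryloxy groups on both ortho carbons enforce, and it needs the twelve-atom strap D–O–C–CH2CH2–B–O to fold over one face of ring A in both chair transition states, which its two ether hinges and the ethylene link should permit. The ring D aryl group on the central allyl carbon stabilises the diyl-like character of both transition states, and the 1,1-disubstituted styrene is far above its ceiling temperature and should not polymerise.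

Step 13
Reactants: 22 carbon-bridged para-(2-arylallyl)phenol
Product: 23 trimethyl ether with exocyclic methylene
Conditions: MeI, K2CO3, DMF, rt
Reagents that add atoms: iodomethane, CI
Why: Williamson methylation caps the newly freed guaiacol-type phenol, which periodate would otherwise oxidise to a quinone in the next step, and the extra methyl costs no step because it leaves with the others at the end.

Step 14
Reactants: 23 trimethyl ether with exocyclic methylene
Product: 25 macrocyclic aryl benzyl ketone, via vicinal diol 24 (not isolated)
Conditions: OsO4 (cat.), NaIO4, 2,6-lutidine, 1,4-dioxane/H2O, rt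
Reagents that add atoms: OsO4, O=[Os](=O)(=O)=O (delivers the oxygen); NaIO4, [Na+].[O-]I(=O)(=O)=O (restores it)
Why: In this Lemieux–Johnson cleavage OsO4 dihydroxylates the only alkene to diol 24 and periodate cleaves it to the ketone and formaldehyde, which excises the surplus carbon.

Step 15
Reactants: 25 macrocyclic aryl benzyl ketone
Product: 27 trimethyl ether of the target, via benzylic carbinol 26 (not isolated)
Conditions: Et3SiH, CF3CO2H, CH2Cl2, 0 °C to rt
Reagents that add atoms: none
Why: In this Kursanov–Parnes ionic hydrogenation the protonated aryl ketone takes up hydride to give carbinol 26, which ionises to a benzylic cation stabilised by the ortho aryloxy group of ring D and is reduced again, and Friedel–Crafts closure to a xanthene is blocked because both ring C carbons ortho to the ether oxygen are substituted.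

Step 16
Reactants: 27 trimethyl ether of the target
Product: 28 CNP0290892.0 (target)
Conditions: BBr3, CH2Cl2, −78 °C to rt; then H2O
Reagents that add atoms: none
Why: Lewis acid ether cleavage with BBr3 removes all three aryl methyl ethers through borate esters and leaves the diaryl ethers and both ethylene bridges intact, which is the customary final step for bis(bibenzyl) phenols.

**Compound list**

1 | o-vanillin (2-hydroxy-3-methoxybenzaldehyde) | COc1cccc(C=O)c1O | starting material
2 | 3-methoxy-2-(methoxymethoxy)benzaldehyde | COCOc1c(OC)cccc1C=O | intermediate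
3 | 3-methoxy-2-(methoxymethoxy)phenyl formate | COCOc1c(OC)cccc1OC=O | intermediate (not isolated)
4 | 3-methoxy-2-(methoxymethoxy)phenol | COCOc1c(OC)cccc1O | intermediate
5 | 4-fluorobenzaldehyde | O=Cc1ccc(F)cc1 | starting material
6 | 4-[3-methoxy-2-(methoxymethoxy)phenoxy]benzaldehyde | COCOc1c(OC)cccc1Oc1ccc(C=O)cc1 | intermediate
7 | 2-bromophenol | Oc1ccccc1Br | starting material
8 | 2-fluoro-3-methoxybenzaldehyde | COc1cccc(C=O)c1F | starting material
9 | 2-(2-bromophenoxy)-3-methoxybenzaldehyde | COc1cccc(C=O)c1Oc1ccccc1Br | intermediate
10 | [2-(2-bromophenoxy)-3-methoxyphenyl]methanol | COc1cccc(CO)c1Oc1ccccc1Br | intermediate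
11 | [2-(2-bromophenoxy)-3-methoxybenzyl]triphenylphosphonium bromide | COc1cccc(C[P+](c2ccccc2)(c2ccccc2)c2ccccc2)c1Oc1ccccc1Br.[Br-] | intermediate
12 | [2-(2-bromophenoxy)-3-methoxybenzylidene]triphenylphosphorane | COc1cccc(C=P(c2ccccc2)(c2ccccc2)c2ccccc2)c1Oc1ccccc1Br | intermediate (not isolated)
13 | stilbene: ring C [2-(2-bromophenoxy)-3-methoxyphenyl]–CH=CH–ring B [4-(3-methoxy-2-(methoxymethoxy)phenoxy)phenyl], E/Z mixture | COCOc1c(OC)cccc1Oc1ccc(C=Cc2cccc(OC)c2Oc2ccccc2Br)cc1 | intermediate
14 | bibenzyl from 13 (CH2CH2 in place of CH=CH), MOM ether and aryl bromide retained | COCOc1c(OC)cccc1Oc1ccc(CCc2cccc(OC)c2Oc2ccccc2Br)cc1 | intermediate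
15 | 2-(4-{2-[2-(2-bromophenoxy)-3-methoxyphenyl]ethyl}phenoxy)-6-methoxyphenol | COc1cccc(Oc2ccc(CCc3cccc(OC)c3Oc3ccccc3Br)cc2)c1O | intermediate
16 | 2-bromoprop-2-en-1-ol | OCC(Br)=C | starting material
17 | pinacol boronate of 15 (Bpin in place of Br on ring D) | COc1cccc(Oc2ccc(CCc3cccc(OC)c3Oc3ccccc3B3OC(C)(C)C(C)(C)O3)cc2)c1O | intermediate (not isolated)
18 | 2-[4-(2-{2-[2-(3-hydroxyprop-1-en-2-yl)phenoxy]-3-methoxyphenyl}ethyl)phenoxy]-6-methoxyphenol | COc1cccc(Oc2ccc(CCc3cccc(OC)c3Oc3ccccc3C(=C)CO)cc2)c1O | intermediate
19 | 17-membered ether macrocycle: ring A O2–CH2–C(=CH2)–ring D (ortho)–O–ring C–CH2CH2–ring B (para)–O–ring A C3; OMe on ring A C1 and on ring C | COc1cccc2c1OCC(=C)c1ccccc1Oc1c(OC)cccc1CCc1ccc(O2)cc1 | intermediate (key-step precursor)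
20 | macrocyclic 6-methoxy-6-(2-arylallyl)cyclohexa-2,4-dienone (allyl CH2 on the OMe-bearing carbon), racemic | COC12C=CC=C(Oc3ccc(CCc4cccc(OC)c4Oc4ccccc4C(=C)C1)cc3)C2=O | intermediate (not isolated)
21 | macrocyclic 4-(2-arylallyl)cyclohexa-2,5-dienone (allyl CH2 on the para carbon), racemic | COC1=CC2C=C(Oc3ccc(CCc4cccc(OC)c4Oc4ccccc4C(=C)C2)cc3)C1=O | intermediate (not isolated)
22 | carbon-bridged 17-membered macrocycle: ring A C5–CH2–C(=CH2)–ring D, free C2–OH, OMe on ring A C1 and on ring C | COc1cc2cc(c1O)Oc1ccc(cc1)CCc1cccc(OC)c1Oc1ccccc1C(=C)C2 | intermediate (key-step product)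
23 | O-methyl ether of 22 | COc1cc2cc(c1OC)Oc1ccc(cc1)CCc1cccc(OC)c1Oc1ccccc1C(=C)C2 | intermediate
24 | 1,2-diol from 23 [C(OH)(CH2OH) in place of C(=CH2)], racemic | COc1cc2cc(c1OC)Oc1ccc(cc1)CCc1cccc(OC)c1Oc1ccccc1C(O)(CO)C2 | intermediate (not isolated)
25 | macrocyclic ketone, ring D–C(=O)–CH2–ring A | COc1cc2cc(c1OC)Oc1ccc(cc1)CCc1cccc(OC)c1Oc1ccccc1C(=O)C2 | intermediate
26 | macrocyclic carbinol, ring D–CH(OH)–CH2–ring A, racemic | COc1cc2cc(c1OC)Oc1ccc(cc1)CCc1cccc(OC)c1Oc1ccccc1C(O)C2 | intermediate (not isolated)
27 | tri-O-methyl ether of the target | COc1cc2cc(c1OC)Oc1ccc(cc1)CCc1cccc(OC)c1Oc1ccccc1CC2 | intermediate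
28 | CNP0290892.0 | Oc1cc2cc(c1O)Oc1ccc(cc1)CCc1cccc(O)c1Oc1ccccc1CC2 | target

**Step count**

Total step count: 16.
Longest linear sequence: 13 (steps 1–3 or steps 4–6, then steps 7–16).

**Steps most likely to fail**

Step 12. The strap may not let the allyl unit fold over ring A. In that case cleavage of the allyl–oxygen bond with ring opening, or drift of the exocyclic double bond into conjugation, could overtake the two sigmatropic shifts. The fallback uses known chemistry, sets out from 15 and rejoins the route at 27. NBS (MeCN, 0 °C) should brominate ring A para to the free hydroxyl, because both ortho carbons are blocked, to give the para-bromophenol F1. MeI and K2CO3 cap it as the dibromo trimethyl ether F2. Double bromine–lithium exchange (n-BuLi, THF, −78 °C) with a DMF quench gives the dialdehyde F3. Intramolecular McMurry coupling (TiCl4, Zn, THF, reflux, high dilution), an established closure for bis(bibenzyl) rings, gives the macrocyclic stilbene F4. H2 over Pd/C saturates it to 27, and step 16 follows as before.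

Step 11. Intermolecular etherification to oligomers, and N-alkylation of the reduced azodicarboxylate in place of the hindered phenol, may outrun ring closure. The fallback separates activation from closure, sets out from 18 and returns at 19. An Appel reaction (CBr4, PPh3, CH2Cl2, 0 °C), which leaves the phenol alone, gives the allylic bromide F5. Slow addition of this bromide to Cs2CO3 in DMF at 60 °C closes the ring by Williamson etherification of the caesium phenoxide, with no competing nitrogen nucleophile present.

Step 10. Borylation of the hindered ortho-aryloxy bromide may be sluggish, and protodeboronation of the boronate in aqueous base may drain material. The fallback reverses the polarity, sets out from 15 and returns at 18. The arene stays the electrophile and the C3 unit becomes the nucleophile. Hydrostannation of propargyl alcohol with Bu3SnH under Mo(CO)3(CNtBu)3 catalysis gives 2-(tributylstannyl)prop-2-en-1-ol F6. Stille coupling of this stannane with 15 (Pd(PPh3)4, CuI, DMF, 80 °C) forms the same ring D–C(vinyl) bond without any aryl boronate.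

**Further compounds**

F1 | step 12 | 4-bromo-2-(4-{2-[2-(2-bromophenoxy)-3-methoxyphenyl]ethyl}phenoxy)-6-methoxyphenol | COc1cc(Br)cc(Oc2ccc(CCc3cccc(OC)c3Oc3ccccc3Br)cc2)c1O
F2 | step 12 | O-methyl ether of F1 (dibromo trimethyl ether) | COc1cc(Br)cc(Oc2ccc(CCc3cccc(OC)c3Oc3ccccc3Br)cc2)c1OC
F3 | step 12 | dialdehyde (CHO in place of both Br of F2) | COc1cc(C=O)cc(Oc2ccc(CCc3cccc(OC)c3Oc3ccccc3C=O)cc2)c1OC
F4 | step 12 | macrocyclic stilbene, ring D–CH=CH–ring A (configuration not fixed) | COc1cc2cc(c1OC)Oc1ccc(cc1)CCc1cccc(OC)c1Oc1ccccc1C=C2
F5 | step 11 | allylic bromide of 18 (CH2Br in place of CH2OH) | COc1cccc(Oc2ccc(CCc3cccc(OC)c3Oc3ccccc3C(=C)CBr)cc2)c1O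
F6 | step 10 | 2-(tributylstannyl)prop-2-en-1-ol | CCCC[Sn](CCCC)(CCCC)C(=C)CO
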